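## Analysis of the target

Target 19 is an isoflavan. Its benzo ring (ring A, C4a–C8a) carries a hydroxyl at C7, and its dihydropyran ring (ring C: O1, C2, C3, C4) carries ring B at C3. Ring B has a methoxy group at C2', hydroxyls at C3' and C4', and a 2-methylbut-3-en-2-yl (reverse prenyl) group at C5'. C3 is the only stereocentre and is (R) (C2 > C1' > C4 > H); it sits between two methylene groups, so nothing nearby can relay its configuration, but once set it has no pathway for epimerisation. The sensitive parts are the C3'/C4' catechol (oxidised to an ortho-quinone in air under base), the terminal vinyl group (lost in any hydrogenation) and the ortho-(1,1-dimethylallyl)phenol at C4'/C5' (closes to a dihydrobenzofuran under acid). The synthesis is hard for three reasons: four aromatic oxygens must be told apart, a quaternary benzylic carbon must be placed at C5' only, and an isolated stereocentre must be made by enantiofacial control alone. The order of events is also constrained, because every reductive step must precede the arrival of the vinyl group and the last deprotection may use neither acid nor hydrogen. The strategy rests on one feature: C2–C3–C4 of ring C, with ring B on the central carbon, is the skeleton of a 2-arylacrolein, and ring A is a resorcinol monoether whose ortho carbon para to the second oxygen is C4a. Joining C4 to C4a and O1 to C2 in one operation gives an isoflav-3-ene, whose C3=C4 double bond is the handle for setting C3 by asymmetric hydrogenation.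

## Retrosynthetic reasoning

**19 ⇒ 18.** The last bonds cut are the two O–Si bonds at O3' and O7. Silyl groups are chosen because fluoride removes them without acid or reduction, so the vinyl group and the ortho-(dimethylallyl)phenol survive.

**18 ⇒ 16 (through 17).** The C5'–C(quaternary) bond is cut by a retro-Claisen step to the O4' prenyl ether 16. A tertiary benzylic carbon bearing a vinyl group next to a phenol is the imprint of a [3,3] shift; direct electrophilic alkylation would give the linear prenyl isomer. The forward reaction must deliver the allyl unit to C5' and not to C3', which the silyloxy group at C3' secures. It must also come after all hydrogenations.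

**16 ⇒ 14 + 15.** The O4'–CH2 bond is cut to phenol 14 and allylic bromide 15. This requires O4' to be the only free oxygen in 14.

**14 ⇒ 13.** The O4'–benzyl bond is cut. A benzyl ether distinguishes O4' from the silylated O3' and O7, and is removed by hydrogenolysis at a stage where the molecule holds no alkene.

**13 ⇒ 12.** The C3–H and C4–H bonds are removed to give the flat C3=C4 alkene of isoflav-3-ene 12. The precursor is then achiral, and the stereocentre comes from a catalyst instead of from the starting materials. The forward reaction must distinguish the two faces of a trisubstituted aryl alkene that has no directing group.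

**12 ⇒ 9 + 7 (through 10 and 11).** Ring C is opened at C4–C4a and O1–C2. This is the disconnection that carries the route, because it divides the skeleton into a ring A phenol 9 and a ring B enal 7 of similar size and forms the ring and both bonds in one operation. The forward reaction needs a boron template that ties the phenol oxygen to the aldehyde, so that the ortho carbon attacks the carbonyl carbon and the resulting quinone methide closes by electrocyclisation.

**7 ⇒ 6 ⇒ 5 ⇒ 4.** The exocyclic methylene carbon (C2 of the target) is removed by a retro-Mannich step to arylacetaldehyde 6. The aldehyde carbon of 6 (C4 of the target) is removed by a retro-Wittig homologation through enol ether 5 to benzaldehyde 4. The formyl group of 4 is the anchor that fixes the substitution pattern of ring B.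

**4 ⇒ 3 ⇒ 2 ⇒ 1.** The O2–methyl, O3–silyl and O4–benzyl bonds are cut in turn back to 1. The three hydroxyls of 1 differ in acidity and in hydrogen bonding to the formyl group, which is what allows them to be addressed one after another.

**9 ⇒ 8.** One O–Si bond is cut to the symmetrical diol 8. The silyl ether blocks one oxygen, activates the para carbon that becomes C4a, and leaves with the other silyl group at the end.

## Alternatives that were turned down

**Alternative 1:** The disconnection cuts C3–C1' and C4–C4a and builds C3 and C4 from a two-carbon vinylboron unit. In the forward key step a ring B aryllithium adds to a vinylboronic ester to give a boron ate complex. A palladium catalyst with a chiral ferrocenyl bisphosphine then couples this with a ring A aryl bromide: 1,2-migration of the aryl group from boron to carbon forms C3–C1', and reductive elimination forms C4–C4a. The product is the benzylic boronate A1, (R)-2-{2-[2,4-bis(tert-butyldimethylsilyloxy)phenyl]-1-[4-(tert-butyldimethylsilyloxy)-2-methoxy-5-(2-methylbut-3-en-2-yl)-3-{[2-(trimethylsilyl)ethoxy]methoxy}phenyl]ethyl}-4,4,5,5-tetramethyl-1,3,2-dioxaborolane.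
- For it: C3 is set in the bond-forming event itself, the route is convergent, and no hydrogenation is needed, so the reverse prenyl group can be on ring B from the start. On these points it is stronger than the chosen strategy.
- Against it: no ring is closed. After A1, C2 must still be inserted by a Matteson homologation, the boronate oxidised, the phenols released, ring C closed at O1–C2 and the acetal at O3' removed, which is four to five further operations. The migrating aryl group is electron-rich and has an ortho methoxy group, and the aryl bromide is electron-rich and has an ortho silyloxy group; both slow the steps that control yield and selectivity. Removing the acetal from the hindered O3' at the end needs forcing fluoride or a Lewis acid next to the acid-sensitive dimethylallyl phenol.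
- Comparison: the chosen strategy forms two ring bonds and ring C in one step from two simple fragments and has a shorter path after the key step.

**Alternative 2:** The disconnection cuts O1–C8a and derives ring A from a para-alkylphenol that has no oxygen at C8a. In the forward key step the 4-alkyl-4-methoxycyclohexa-2,5-dienone from oxidative dearomatisation is treated with a catalytic amidine base. The C2 hydroxyl adds to C8a in a 6-exo-trig oxa-Michael reaction, which forms O1–C8a and closes ring C. A sulfonic acid then removes the methoxy group from C4a and rearomatises ring A. The product is A2, (3R)-3-[3,4-bis(tert-butyldimethylsilyloxy)-2-methoxy-5-(2-methylbut-3-en-2-yl)phenyl]chroman-7-ol.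
- For it: C3 would be set earlier in an open chain, for instance by auxiliary-controlled alkylation, which gives more certainty about absolute configuration than a catalyst acting on a hindered alkene. The C7 hydroxyl emerges free and distinct from the ring B oxygens, and the reverse prenyl group can be carried through. On these points it is as strong or stronger.
- Against it: the phenol must be oxidised with a hypervalent iodine reagent in a molecule that also holds a very electron-rich ring B and a terminal alkene. The primary hydroxyl lies five atoms from the ipso carbon and would compete for the phenoxonium ion to give a spiro ether, so it would need masking and unmasking. The acid step has a dienone–phenol rearrangement as a competing path. The open-chain precursor costs more steps and a stoichiometric auxiliary.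
- Comparison: the chosen strategy offers a shorter and more convergent assembly with no oxidation of an electron-rich arene, and accepts a catalyst-controlled hydrogenation as the price.

**Alternative 3:** The disconnection cuts C4–C4a in a chain that already holds O1–C2 and the C3 stereocentre. In the forward key step a redox-active ester is reduced at the cathode with a nickel bipyridine catalyst. Loss of carbon dioxide gives the primary C4 radical, which is captured by nickel inserted into the C4a–Br bond; reductive elimination closes ring C. The product is A3, (3R)-3-[4-(benzyloxy)-2-methoxy-3-{[2-(trimethylsilyl)ethoxy]methoxy}phenyl]-7-(triisopropylsilyloxy)chroman.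
- For it: C3 is fixed before cyclisation, for example by asymmetric conjugate arylation of an unhindered acceptor, and cannot epimerise. The acetal at O3' cannot migrate to O4', unlike a silyl group. On these two points it is stronger than the chosen strategy.
- Against it: the primary radical sits next to the carbon bearing ring B and four atoms from the ipso carbon of ring A, so 1,2-aryl shift and ipso attack on the aryl ether compete with capture by nickel. Hydrodehalogenation and reduction of the radical to the alkane are further losses at the cathode. The substrate needs about five steps, and the reaction needs an electrochemical cell.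
- Comparison: after A3 the endgame is the same as in the chosen route (debenzylation, prenylation, Claisen rearrangement, deprotection), so nothing is saved there. The chosen strategy reaches the same stage in fewer steps with ordinary reagents.

Key step: step 8

## Route

Assumption: the (S)-configured phosphinooxazoline ligand in step 9 is taken to deliver hydrogen to the face of 12 that gives (3R)-13; the sense must be confirmed on the first run, and the (R)-ligand is used if it proves opposite.

Abbreviations in step 9: tBu-PHOX is 4-tert-butyl-2-[2-(diphenylphosphino)phenyl]-4,5-dihydrooxazole, cod is cycloocta-1,5-diene, and BArF is tetrakis[3,5-bis(trifluoromethyl)phenyl]borate.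

Step 1
Reactants: 1 2,3,4-trihydroxybenzaldehyde
Product: 2 4-(benzyloxy)-2,3-dihydroxybenzaldehyde
Conditions: BnBr (1.0 equiv), NaHCO3, NaI (cat.), DMF, 40 °C
Reagents that add atoms: benzyl bromide, BrCc1ccccc1
Why: Williamson etherification under hydrogencarbonate; the C4 hydroxyl, para to the formyl group, is the most acidic and its phenoxide is not chelated, whereas O2 is held in a hydrogen bond to the carbonyl and O3 is flanked on both sides, so one equivalent of halide should alkylate O4 only.

Step 2
Reactants: 2 4-(benzyloxy)-2,3-dihydroxybenzaldehyde
Product: 3 4-(benzyloxy)-2-hydroxy-3-(triisopropylsilyloxy)benzaldehyde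
Conditions: TIPSCl (1.1 equiv), imidazole, DMF, 0 °C → rt
Reagents that add atoms: chlorotriisopropylsilane, CC(C)[Si](Cl)(C(C)C)C(C)C
Why: Imidazole-mediated silylation of a phenol; the C2 hydroxyl is deactivated by its hydrogen bond to the aldehyde, so the C3 hydroxyl should react first, and a silyl ether on O2 would be activated by the ortho formyl group and lost on aqueous work-up.

Step 3
Reactants: 3 4-(benzyloxy)-2-hydroxy-3-(triisopropylsilyloxy)benzaldehyde
Product: 4 4-(benzyloxy)-2-methoxy-3-(triisopropylsilyloxy)benzaldehyde
Conditions: MeI, K2CO3, acetone, rt
Reagents that add atoms: iodomethane, CI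
Why: Williamson O-methylation of the chelated, acidic C2 hydroxyl; the doubly flanked triisopropylsilyl ether on O3 is expected to stay in place under mild anhydrous carbonate conditions.

Step 4
Reactants: 4 4-(benzyloxy)-2-methoxy-3-(triisopropylsilyloxy)benzaldehyde
Product: 5 1-(benzyloxy)-3-methoxy-4-(2-methoxyethenyl)-2-(triisopropylsilyloxy)benzene (E/Z mixture)
Conditions: Ph3P(CH2OMe)Cl, KOtBu, THF, 0 °C → rt
Reagents that add atoms: (methoxymethyl)triphenylphosphonium chloride, [Cl-].COC[P+](c1ccccc1)(c1ccccc1)c1ccccc1
Why: Wittig methoxymethylenation of a non-enolisable aromatic aldehyde; the E/Z mixture is of no consequence because both isomers hydrolyse to the same aldehyde.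

Step 5
Reactants: 5 1-(benzyloxy)-3-methoxy-4-(2-methoxyethenyl)-2-(triisopropylsilyloxy)benzene
Product: 6 2-[4-(benzyloxy)-2-methoxy-3-(triisopropylsilyloxy)phenyl]acetaldehyde
Conditions: aq. HCl (2 M), THF, 50 °C; used crude
Reagents that add atoms: water, O
Why: Acid-catalysed enol ether hydrolysis (C-protonation, hemiacetal, loss of methanol) gives the one-carbon homologated aldehyde; dilute acid should leave the hindered aryl silyl ether and the benzyl ether intact, and the sensitive arylacetaldehyde is carried on without chromatography.

Step 6
Reactants: 6 2-[4-(benzyloxy)-2-methoxy-3-(triisopropylsilyloxy)phenyl]acetaldehyde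
Product: 7 2-[4-(benzyloxy)-2-methoxy-3-(triisopropylsilyloxy)phenyl]prop-2-enal
Conditions: aq. HCHO (37%), pyrrolidine (10 mol%), EtCO2H (10 mol%), i-PrOH, 45 °C; stored cold with BHT and used at once
Reagents that add atoms: formaldehyde, C=O
Why: Amine-catalysed Mannich α-methylenation; the enamine of 6 adds to the iminium ion of formaldehyde and the Mannich base eliminates the amine to give the 2-arylacrolein. Compound 6 has a single, benzylically activated α-position, and the product is kept cold and stabilised because α-aryl acroleins dimerise readily.

Step 7
Reactants: 8 resorcinol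
Product: 9 3-(triisopropylsilyloxy)phenol
Conditions: 8 (3 equiv), TIPSCl (1 equiv), imidazole, DMF, 0 °C → rt
Reagents that add atoms: chlorotriisopropylsilane, CC(C)[Si](Cl)(C(C)C)C(C)C
Why: Statistical monosilylation of a symmetrical diol used in excess; the water-soluble excess of 8 is washed out and the small amount of bis-ether is removed by chromatography.

Step 8
Reactants: 9 3-(triisopropylsilyloxy)phenol; 7 2-[4-(benzyloxy)-2-methoxy-3-(triisopropylsilyloxy)phenyl]prop-2-enal
Product: 12 3-[4-(benzyloxy)-2-methoxy-3-(triisopropylsilyloxy)phenyl]-7-(triisopropylsilyloxy)-2H-chromene, via benzodioxaborin 10 (not isolated), via ortho-quinone methide 11 (not isolated)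
Conditions: PhB(OH)2 (1.1 equiv), EtCO2H (0.3 equiv), BHT (cat.), toluene, reflux with azeotropic removal of water; 7 added slowly
Reagents that add atoms: none
Why: Phenol 9 and PhB(OH)2 form a mixed aryl phenylboronate whose boron binds the carbonyl oxygen of 7, so that the ortho carbon C6 of 9 attacks the aldehyde carbon through a six-membered cyclic transition state (templated Friedel–Crafts hydroxyalkylation) and forms C4–C4a; loss of water then closes the boronate to benzodioxaborin 10. On continued heating with the carboxylic acid, 10 expels the phenylboronate unit and gives the vinyl ortho-quinone methide 11, an oxatriene O1=C8a–C4a=C4–C3=C2. Ring C is closed by thermal disrotatory oxa-6π electrocyclisation of 11, which forms O1–C2 and restores the aromaticity of ring A. The closest known reaction type is the PhB(OH)2-mediated ortho-condensation of phenols with α,β-unsaturated aldehydes to 2H-chromenes, of which the α-aryl, β-unsubstituted enal 7 is an unusual member. No stereocentre is created, because C2 becomes a methylene group and C3 and C4 are trigonal. The step needs attack at the ortho carbon para to the silyloxy group and 1,2-addition instead of conjugate addition. The boron tether can reach only an ortho carbon; the one between the two oxygens is shielded by the triisopropylsilyl group, while the other is activated from the para position. The same tether holds the carbonyl carbon, not the remote methylene terminus, next to the ring, and slow addition with a radical inhibitor should keep the concentration of free 7 low enough to limit its self-condensation.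

Step 9
Reactants: 12 3-[4-(benzyloxy)-2-methoxy-3-(triisopropylsilyloxy)phenyl]-7-(triisopropylsilyloxy)-2H-chromene
Product: 13 (3R)-3-[4-(benzyloxy)-2-methoxy-3-(triisopropylsilyloxy)phenyl]-7-(triisopropylsilyloxy)chroman
Conditions: [Ir(cod)((S)-tBu-PHOX)]BArF (2 mol%), H2 (50 bar), CH2Cl2, rt
Reagents that add atoms: none
Why: Asymmetric hydrogenation of an unfunctionalised trisubstituted aryl alkene with a cationic iridium phosphinooxazoline complex, a catalyst class suited to 2H-chromenes; the chiral N,P ligand makes the alkene bind through one enantioface and both hydrogens are delivered to it, which sets C3 as (R). The benzyl and silyl ethers are inert to this homogeneous catalyst.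

Step 10
Reactants: 13 (3R)-3-[4-(benzyloxy)-2-methoxy-3-(triisopropylsilyloxy)phenyl]-7-(triisopropylsilyloxy)chroman
Product: 14 3-methoxy-4-[(3R)-7-(triisopropylsilyloxy)chroman-3-yl]-2-(triisopropylsilyloxy)phenol
Conditions: H2 (1 atm), Pd/C (10%), EtOAc, rt
Reagents that add atoms: none
Why: Hydrogenolysis of the benzyl aryl ether over palladium on carbon; the silyl ethers, the non-benzylic O1–C2 bond and the C3 stereocentre are unaffected, and no alkene is present at this stage.

Step 11
Reactants: 14 3-methoxy-4-[(3R)-7-(triisopropylsilyloxy)chroman-3-yl]-2-(triisopropylsilyloxy)phenol; 15 prenyl bromide (1-bromo-3-methylbut-2-ene)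
Product: 16 (3R)-3-[2-methoxy-4-(3-methylbut-2-enyloxy)-3-(triisopropylsilyloxy)phenyl]-7-(triisopropylsilyloxy)chroman
Conditions: K2CO3, acetone, rt
Reagents that add atoms: prenyl bromide, CC(C)=CCBr
Why: Williamson etherification; the only free phenol, O4', is alkylated at the primary allylic carbon of 15 by SN2 displacement. Mild carbonate at room temperature is chosen to limit migration of the neighbouring silyl group.

Step 12
Reactants: 16 (3R)-3-[2-methoxy-4-(3-methylbut-2-enyloxy)-3-(triisopropylsilyloxy)phenyl]-7-(triisopropylsilyloxy)chroman
Product: 18 3-methoxy-6-(2-methylbut-3-en-2-yl)-4-[(3R)-7-(triisopropylsilyloxy)chroman-3-yl]-2-(triisopropylsilyloxy)phenol, via cyclohexadienone 17 (not isolated)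
Conditions: PhNEt2, 190 °C, argon
Reagents that add atoms: none
Why: Aromatic Claisen rearrangement; the [3,3]-sigmatropic shift through a chair-like transition state joins the dimethyl-substituted allyl terminus to C5', the only ortho carbon that carries hydrogen, and dienone 17 tautomerises to the phenol. Attack at the silyloxy-bearing C3' cannot lead to an aromatic product and reverts, the para carbon C1' is substituted, and the basic solvent suppresses acid-catalysed closure of the product onto its vinyl group.

Step 13
Reactants: 18 3-methoxy-6-(2-methylbut-3-en-2-yl)-4-[(3R)-7-(triisopropylsilyloxy)chroman-3-yl]-2-(triisopropylsilyloxy)phenol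
Product: 19 (3R)-3-[3,4-dihydroxy-2-methoxy-5-(2-methylbut-3-en-2-yl)phenyl]chroman-7-ol
Conditions: TBAF (2.5 equiv), THF, 0 °C, argon; then AcOH
Reagents that add atoms: none
Why: Fluoride-mediated cleavage of both aryl silyl ethers, driven by the strong Si–F bond and the good phenoxide leaving groups; no strong acid, hydrogen or oxidant is involved, so the vinyl group, the ortho-(1,1-dimethylallyl)phenol and C3 are preserved. Quenching with acetic acid under argon protects the catechol from aerial oxidation.

## Compound list

1 | 2,3,4-trihydroxybenzaldehyde | O=Cc1ccc(O)c(O)c1O | starting material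
2 | 4-(benzyloxy)-2,3-dihydroxybenzaldehyde | O=Cc1ccc(OCc2ccccc2)c(O)c1O | intermediate
3 | 4-(benzyloxy)-2-hydroxy-3-(triisopropylsilyloxy)benzaldehyde | O=Cc1ccc(OCc2ccccc2)c(O[Si](C(C)C)(C(C)C)C(C)C)c1O | intermediate
4 | 4-(benzyloxy)-2-methoxy-3-(triisopropylsilyloxy)benzaldehyde | COc1c(C=O)ccc(OCc2ccccc2)c1O[Si](C(C)C)(C(C)C)C(C)C | intermediate
5 | 1-(benzyloxy)-3-methoxy-4-(2-methoxyethenyl)-2-(triisopropylsilyloxy)benzene (E/Z mixture) | COC=Cc1ccc(OCc2ccccc2)c(O[Si](C(C)C)(C(C)C)C(C)C)c1OC | intermediate
6 | 2-[4-(benzyloxy)-2-methoxy-3-(triisopropylsilyloxy)phenyl]acetaldehyde | O=CCc1ccc(OCc2ccccc2)c(O[Si](C(C)C)(C(C)C)C(C)C)c1OC | intermediate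
7 | 2-[4-(benzyloxy)-2-methoxy-3-(triisopropylsilyloxy)phenyl]prop-2-enal | C=C(C=O)c1ccc(OCc2ccccc2)c(O[Si](C(C)C)(C(C)C)C(C)C)c1OC | intermediate
8 | resorcinol | Oc1cccc(O)c1 | starting material
9 | 3-(triisopropylsilyloxy)phenol | Oc1cccc(O[Si](C(C)C)(C(C)C)C(C)C)c1 | intermediate
10 | 4-{1-[4-(benzyloxy)-2-methoxy-3-(triisopropylsilyloxy)phenyl]ethenyl}-2-phenyl-7-(triisopropylsilyloxy)-4H-1,3,2-benzodioxaborin (racemic at C4) | C=C(c1ccc(OCc2ccccc2)c(O[Si](C(C)C)(C(C)C)C(C)C)c1OC)C1OB(c2ccccc2)Oc2cc(O[Si](C(C)C)(C(C)C)C(C)C)ccc21 | intermediate
11 | 6-{2-[4-(benzyloxy)-2-methoxy-3-(triisopropylsilyloxy)phenyl]prop-2-en-1-ylidene}-3-(triisopropylsilyloxy)cyclohexa-2,4-dien-1-one | C=C(C=C1C=CC(O[Si](C(C)C)(C(C)C)C(C)C)=CC1=O)c1ccc(OCc2ccccc2)c(O[Si](C(C)C)(C(C)C)C(C)C)c1OC | intermediate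
12 | 3-[4-(benzyloxy)-2-methoxy-3-(triisopropylsilyloxy)phenyl]-7-(triisopropylsilyloxy)-2H-chromene | COc1c(C2=Cc3ccc(O[Si](C(C)C)(C(C)C)C(C)C)cc3OC2)ccc(OCc2ccccc2)c1O[Si](C(C)C)(C(C)C)C(C)C | intermediate
13 | (3R)-3-[4-(benzyloxy)-2-methoxy-3-(triisopropylsilyloxy)phenyl]-7-(triisopropylsilyloxy)chroman | COc1c([C@@H]2COc3cc(O[Si](C(C)C)(C(C)C)C(C)C)ccc3C2)ccc(OCc2ccccc2)c1O[Si](C(C)C)(C(C)C)C(C)C | intermediate
14 | 3-methoxy-4-[(3R)-7-(triisopropylsilyloxy)chroman-3-yl]-2-(triisopropylsilyloxy)phenol | COc1c([C@@H]2COc3cc(O[Si](C(C)C)(C(C)C)C(C)C)ccc3C2)ccc(O)c1O[Si](C(C)C)(C(C)C)C(C)C | intermediate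
15 | prenyl bromide (1-bromo-3-methylbut-2-ene) | CC(C)=CCBr | starting material
16 | (3R)-3-[2-methoxy-4-(3-methylbut-2-enyloxy)-3-(triisopropylsilyloxy)phenyl]-7-(triisopropylsilyloxy)chroman | COc1c([C@@H]2COc3cc(O[Si](C(C)C)(C(C)C)C(C)C)ccc3C2)ccc(OCC=C(C)C)c1O[Si](C(C)C)(C(C)C)C(C)C | intermediate
17 | 3-methoxy-6-(2-methylbut-3-en-2-yl)-4-[(3R)-7-(triisopropylsilyloxy)chroman-3-yl]-2-(triisopropylsilyloxy)cyclohexa-2,4-dien-1-one (mixture of epimers at C6) | COC1=C(O[Si](C(C)C)(C(C)C)C(C)C)C(=O)C(C(C)(C)C=C)C=C1[C@@H]1COc2cc(O[Si](C(C)C)(C(C)C)C(C)C)ccc2C1 | intermediate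
18 | 3-methoxy-6-(2-methylbut-3-en-2-yl)-4-[(3R)-7-(triisopropylsilyloxy)chroman-3-yl]-2-(triisopropylsilyloxy)phenol | COc1c([C@@H]2COc3cc(O[Si](C(C)C)(C(C)C)C(C)C)ccc3C2)cc(C(C)(C)C=C)c(O)c1O[Si](C(C)C)(C(C)C)C(C)C | intermediate
19 | (3R)-3-[3,4-dihydroxy-2-methoxy-5-(2-methylbut-3-en-2-yl)phenyl]chroman-7-ol | C=CC(C)(C)c1cc([C@@H]2COc3cc(O)ccc3C2)c(OC)c(O)c1O | target

## Step count and least certain steps

Total: 13 steps. Longest linear sequence: 12 steps, from 1 to 19 (steps 1–6 and 8–13); step 7 is the one-step side branch to 9.

**Step 8 (key step).** The most likely failure is thermal self-condensation or polymerisation of enal 7 at reflux before the boron template captures it. Conjugate attack of the phenol at the unsubstituted methylene terminus is a second risk, since α-aryl, β-unsubstituted enals are little explored in this condensation. The fallback sets out from 7 and returns at 12, and makes the same two bonds in two polar operations. 4-Bromoresorcinol F1 is silylated (TIPSCl, imidazole) at the hydroxyl remote from bromine to give 2-bromo-5-(triisopropylsilyloxy)phenol F2. Two equivalents of n-BuLi in THF at −78 °C deprotonate the phenol and exchange bromine for lithium, and the aryllithium adds to the carbonyl group of 7 in the cold. This should give the ortho-hydroxybenzylic allylic alcohol 2-{2-[4-(benzyloxy)-2-methoxy-3-(triisopropylsilyloxy)phenyl]-1-hydroxyprop-2-en-1-yl}-5-(triisopropylsilyloxy)phenol F3. Warming F3 in toluene with pyridinium p-toluenesulfonate removes water and generates quinone methide 11, which closes to 12 as in the main route. The bromine fixes the site of C–C bond formation, and the enal is never heated.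

**Step 9.** Poor facial selectivity or incomplete conversion is possible, because ring B carries a methoxy group and a bulky silyloxy group next to the alkene and is twisted out of its plane. Migration of the double bond to the C2–C3 enol ether position under the acidic iridium hydride would erode the selectivity further. The fallback sets out from 12 and returns at 14. Hydrogenation of 12 over Pd/C in EtOAc/EtOH reduces the alkene and cleaves the benzyl ether in one operation and should give racemic 3-methoxy-4-[7-(triisopropylsilyloxy)chroman-3-yl]-2-(triisopropylsilyloxy)phenol F4. Preparative chromatography on an amylose carbamate chiral stationary phase then separates 14 from its (3S) enantiomer, 3-methoxy-4-[(3S)-7-(triisopropylsilyloxy)chroman-3-yl]-2-(triisopropylsilyloxy)phenol F5. Half of the material is lost, but the configuration no longer depends on a catalyst.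

**Step 12.** At the temperature needed, secondary reactions of the product can compete: an ene-type hydrogen shift from the new phenol to the vinyl group with skeletal reorganisation (abnormal Claisen pathway), closure of the phenol onto the vinyl group, or loss of the prenyl unit. The fallback sets out from 16 and returns at 19. The rearrangement is run as a rearrangement–acylation (butyric anhydride, PhNEt2, 190 °C), so that the phenol is esterified as it forms. This should give 3-methoxy-6-(2-methylbut-3-en-2-yl)-4-[(3R)-7-(triisopropylsilyloxy)chroman-3-yl]-2-(triisopropylsilyloxy)phenyl butanoate F6. F6 is taken directly to 19 by TBAF in THF followed by K2CO3 in MeOH under argon, which removes both silyl groups and the ester.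

**Step 11.** Under carbonate the triisopropylsilyl group may migrate from O3' to the neighbouring O4' phenoxide through pentacoordinate silicon. Alkylation would then occur at O3' and give an ether that cannot rearrange to C5'. The fallback sets out from 14 and returns at 16. It is a Mitsunobu etherification of 14 with 3-methylbut-2-en-1-ol (PPh3, diisopropyl azodicarboxylate, THF, 0 °C), in which the alcohol is activated and no free phenoxide persists. This fallback makes no compound outside the list (F0).

**Step 3.** Silyl migration from O3 to the O2 phenoxide, or partial desilylation, during the basic methylation would give regioisomeric aldehydes that are hard to separate. An imperfect O3/O2 selectivity in step 2 would have the same effect. The fallback sets out from 1 and returns at 4, and fixes each oxygen by an unambiguous operation.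
- Dichlorodiphenylmethane (neat, 170 °C) bridges O3 and O4 and gives 4-hydroxy-2,2-diphenyl-1,3-benzodioxole-5-carbaldehyde F7.
- MeI and K2CO3 in DMF methylate the remaining chelated hydroxyl to give 4-methoxy-2,2-diphenyl-1,3-benzodioxole-5-carbaldehyde F8.
- Aqueous acetic acid at reflux removes the ketal and gives 3,4-dihydroxy-2-methoxybenzaldehyde F9.
- BnBr and NaHCO3 in DMF alkylate the hydroxyl para to the formyl group and give 4-(benzyloxy)-3-hydroxy-2-methoxybenzaldehyde F10.
- TIPSCl and imidazole silylate the last hydroxyl and give 4.

This costs two more steps than the main sequence.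

## Further compounds

F1 | step 8 | 4-bromoresorcinol (4-bromobenzene-1,3-diol) | Oc1ccc(Br)c(O)c1
F2 | step 8 | 2-bromo-5-(triisopropylsilyloxy)phenol | Oc1cc(O[Si](C(C)C)(C(C)C)C(C)C)ccc1Br
F3 | step 8 | 2-{2-[4-(benzyloxy)-2-methoxy-3-(triisopropylsilyloxy)phenyl]-1-hydroxyprop-2-en-1-yl}-5-(triisopropylsilyloxy)phenol (racemic) | C=C(C(O)c1ccc(O[Si](C(C)C)(C(C)C)C(C)C)cc1O)c1ccc(OCc2ccccc2)c(O[Si](C(C)C)(C(C)C)C(C)C)c1OC
F4 | step 9 | racemic 3-methoxy-4-[7-(triisopropylsilyloxy)chroman-3-yl]-2-(triisopropylsilyloxy)phenol | COc1c(C2COc3cc(O[Si](C(C)C)(C(C)C)C(C)C)ccc3C2)ccc(O)c1O[Si](C(C)C)(C(C)C)C(C)C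
F5 | step 9 | 3-methoxy-4-[(3S)-7-(triisopropylsilyloxy)chroman-3-yl]-2-(triisopropylsilyloxy)phenol | COc1c([C@H]2COc3cc(O[Si](C(C)C)(C(C)C)C(C)C)ccc3C2)ccc(O)c1O[Si](C(C)C)(C(C)C)C(C)C
F6 | step 12 | 3-methoxy-6-(2-methylbut-3-en-2-yl)-4-[(3R)-7-(triisopropylsilyloxy)chroman-3-yl]-2-(triisopropylsilyloxy)phenyl butanoate | COc1c([C@@H]2COc3cc(O[Si](C(C)C)(C(C)C)C(C)C)ccc3C2)cc(C(C)(C)C=C)c(OC(=O)CCC)c1O[Si](C(C)C)(C(C)C)C(C)C
F0 | step 11 | none | none
F7 | step 3 | 4-hydroxy-2,2-diphenyl-1,3-benzodioxole-5-carbaldehyde | O=Cc1ccc2OC(c3ccccc3)(c3ccccc3)Oc2c1O
F8 | step 3 | 4-methoxy-2,2-diphenyl-1,3-benzodioxole-5-carbaldehyde | COc1c(C=O)ccc2OC(c3ccccc3)(c3ccccc3)Oc12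
F9 | step 3 | 3,4-dihydroxy-2-methoxybenzaldehyde | COc1c(C=O)ccc(O)c1O
F10 | step 3 | 4-(benzyloxy)-3-hydroxy-2-methoxybenzaldehyde | COc1c(C=O)ccc(OCc2ccccc2)c1O
A1 | alternative 1 | (R)-2-{2-[2,4-bis(tert-butyldimethylsilyloxy)phenyl]-1-[4-(tert-butyldimethylsilyloxy)-2-methoxy-5-(2-methylbut-3-en-2-yl)-3-{[2-(trimethylsilyl)ethoxy]methoxy}phenyl]ethyl}-4,4,5,5-tetramethyl-1,3,2-dioxaborolane | C=CC(C)(C)c1cc([C@@H](Cc2ccc(O[Si](C)(C)C(C)(C)C)cc2O[Si](C)(C)C(C)(C)C)B2OC(C)(C)C(C)(C)O2)c(OC)c(OCOCC[Si](C)(C)C)c1O[Si](C)(C)C(C)(C)C
A2 | alternative 2 | (3R)-3-[3,4-bis(tert-butyldimethylsilyloxy)-2-methoxy-5-(2-methylbut-3-en-2-yl)phenyl]chroman-7-ol | C=CC(C)(C)c1cc([C@@H]2COc3cc(O)ccc3C2)c(OC)c(O[Si](C)(C)C(C)(C)C)c1O[Si](C)(C)C(C)(C)C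
A3 | alternative 3 | (3R)-3-[4-(benzyloxy)-2-methoxy-3-{[2-(trimethylsilyl)ethoxy]methoxy}phenyl]-7-(triisopropylsilyloxy)chroman | COc1c([C@@H]2COc3cc(O[Si](C(C)C)(C(C)C)C(C)C)ccc3C2)ccc(OCc2ccccc2)c1OCOCC[Si](C)(C)C
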